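**Plan**

- Cuts, in retrosynthetic order: (a) the seven O–CH3 bonds; (b) ring C (second dihydrobenzofuran) at O1'–C2' and C2'–C3', plus C3'–aryl; (c) seven-membered ring D at the bond from C8 to the dimethoxyphenyl ring; (d) ring B (first dihydrobenzofuran) at O1–C2 and C2–C3, plus C3–aryl.
- Enabling feature: in each dihydrobenzofuran the ring oxygen sits on central ring A ortho to the ring-A carbon that carries the doubly benzylic C3. The array O–C(ring A)–C(ring A)–C3 is therefore a latent ortho-quinone methide, and C2 with its 4-oxyphenyl group is a one-carbon unit that can arrive as a benzylic sulfonium ylide.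
- Forward: 4'-O-methylresveratrol is formylated on ring A between OH and styryl and O-Boc protected. A three-component annulation (aryl Grignard, Boc shift, ortho-quinone methide, chiral benzylide) then builds ring B, and acid closes ring D. Ortho-formylation, O-Boc protection and a second annulation build ring C, and BBr3 frees the nine phenols.
- Stereochemistry: C2/C3 of ring B come from the (1R,4R,5R)-sulfide of the ylide (reagent control, trans). C8 of ring D comes from C3 in the cation cyclisation (substrate control). C2'/C3' of ring C come from the enantiomeric sulfide.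
- Rings B and C have opposite absolute configuration (pseudo-mirror across ring A). Closing ring D before ring C exists is what tells the two 3-aryl groups apart.

Key step: step 5

Assumption: the benzylide of the (1R,4R,5R)-sulfide is taken to give the (2S,3S) ring, by analogy with the face it uses in carbonyl additions, and its enantiomer the (2R,3R) ring; if the sense is reversed, the two enantiomeric salts exchange places between the two annulation steps, since the route needs both.

Atom labels used below: ring B = O1, C2 (4-oxyphenyl), C3; ring C = O1', C2', C3'; ring D = seven-membered ring with C8 (CH bearing 4-oxyphenyl) and C9 (CH2).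

**Step 1**
Reactants: 1 (1R,4R,5R)-isothiocineole; 2 4-methoxybenzyl alcohol
Product: 3 (1R,4R,5R)-6-(4-methoxybenzyl)-4,7,7-trimethyl-6-thiabicyclo[3.2.1]octan-6-ium tetrafluoroborate (benzyl exo on sulfur)
Conditions: HBF4·OEt2, Et2O/CH2Cl2, 0 °C → rt
Reagents that add atoms: tetrafluoroboric acid (as diethyl etherate), [H+].F[B-](F)(F)F
Why: Acid-promoted S-alkylation of the thioether by the 4-methoxybenzyl cation should occur on the less hindered exo lone pair (the side of the one-carbon bridge), giving one sulfonium diastereomer that crystallises as the tetrafluoroborate.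

**Step 2**
Reactants: 4 (1S,4S,5S)-isothiocineole; 2 4-methoxybenzyl alcohol
Product: 5 (1S,4S,5S)-6-(4-methoxybenzyl)-4,7,7-trimethyl-6-thiabicyclo[3.2.1]octan-6-ium tetrafluoroborate (enantiomer of 3)
Conditions: HBF4·OEt2, Et2O/CH2Cl2, 0 °C → rt
Reagents that add atoms: tetrafluoroboric acid (as diethyl etherate), [H+].F[B-](F)(F)F
Why: Same acid-promoted S-alkylation as in step 1, on the enantiomeric sulfide.

**Step 3**
Reactants: 6 (E)-5-[2-(4-methoxyphenyl)ethenyl]benzene-1,3-diol (4'-O-methylresveratrol)
Product: 7 2,4-dihydroxy-6-[(E)-2-(4-methoxyphenyl)ethenyl]benzaldehyde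
Conditions: POCl3, DMF, MeCN, 0 °C → rt; then H2O, NaOAc, 50 °C
Reagents that add atoms: N,N-dimethylformamide (formyl carbon), CN(C)C=O; water (carbonyl oxygen), O
Why: Vilsmeier–Haack formylation of a 5-substituted resorcinol should go to the ring-A position ortho to one OH and para to the other, next to the styryl group (as with orcinol), and the stilbene alkene is not nucleophilic enough to compete.

**Step 4**
Reactants: 7 2,4-dihydroxy-6-[(E)-2-(4-methoxyphenyl)ethenyl]benzaldehyde
Product: 8 di-tert-butyl {4-formyl-5-[(E)-2-(4-methoxyphenyl)ethenyl]-1,3-phenylene} bis(carbonate)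
Conditions: Boc2O, i-Pr2NEt, DMAP (cat.), THF, 0 °C → rt
Reagents that add atoms: di-tert-butyl dicarbonate, CC(C)(C)OC(=O)OC(=O)OC(C)(C)C
Why: DMAP-catalysed O-acylation of both phenols installs the migrating Boc group on the oxygen ortho to the aldehyde and an acid-labile cap on the para oxygen.

**Step 5**
Reactants: 8 di-tert-butyl {4-formyl-5-[(E)-2-(4-methoxyphenyl)ethenyl]-1,3-phenylene} bis(carbonate); 9 3,5-dimethoxyphenylmagnesium chloride (1.0 M in THF); 3 (1R,4R,5R)-sulfonium tetrafluoroborate
Product: 13 tert-butyl (2S,3S)-3-(3,5-dimethoxyphenyl)-2-(4-methoxyphenyl)-4-[(E)-2-(4-methoxyphenyl)ethenyl]-2,3-dihydro-1-benzofuran-6-yl carbonate, via ylide 10 (not isolated), via ortho-quinone methide 11 (not isolated), via betaine 12 (not isolated)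
Conditions: 9 (1.05 equiv), THF, −78 °C; then 10 [3 (1.5 equiv), LiN(SiMe3)2 (1.4 equiv), THF/CH2Cl2, −78 °C], −78 → 0 °C
Reagents that add atoms: none
Why: Proposed new method: The Grignard reagent 9 adds to the aldehyde of 8 at −78 °C, the magnesium alkoxide takes the neighbouring Boc group (O-to-O shift through a six-membered transition state) and, on warming, the phenoxide expels tert-butyl carbonate to give ortho-quinone methide 11, which ylide 10 attacks at the exocyclic carbon (C3–C2 bond) to give betaine 12 before the phenoxide oxygen displaces sulfide 1 from C2. The closest known reaction types are the organomagnesium-triggered release of ortho-quinone methides from O-Boc salicylaldehydes with capture by a second nucleophile, and the base-mediated formal [4+1] annulation of ortho-quinone methides with sulfonium ylides to trans-2,3-dihydrobenzofurans; running both in one flask with a semi-stabilised, sulfide-derived chiral benzylide is the untested part. Ring B closes in the 5-exo-tet mode (O1 attacks C2, the sulfide leaves, inversion at C2). C2 is set by the reagent, since the bicyclic sulfide fixes the ylide conformation and shields one face of the ylide carbon as in its additions to aldehydes and imines, and C3 is set relative to C2 by the trans preference of addition and closure (the cis betaine closes more slowly and reverts), which should give (2S,3S). The step needs 1,2-addition of 9 to the aldehyde and not to the two aryl carbonates (the aldehyde is far more electrophilic at −78 °C and only 1.05 equiv is used), no second aryl addition to 11 (11 forms only above about −40 °C, when 9 is spent), and conjugate attack of 10 on 11 alone (the ortho-quinone methide is the only strong acceptor present and rearomatisation drives the addition).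

**Step 6**
Reactants: 13 tert-butyl (2S,3S)-dihydrobenzofuranyl carbonate with the 4-methoxystyryl group
Product: 14 tetracyclic phenol (rings A, B, D): ring B (2S,3S), C8 (S) bearing 4-methoxyphenyl, free OH on ring A
Conditions: CF3CO2H, CH2Cl2, 0 °C → rt
Reagents that add atoms: none
Why: Acidolysis of the aryl tert-butyl carbonate and protonation of the stilbene at C9 give the anisyl-stabilised cation at C8, which the 3,5-dimethoxyphenyl ring on C3 (the only arene within reach) captures ortho/para to its methoxy groups in an intramolecular Friedel–Crafts hydroarylation; the 4-methoxyphenyl group should take the exo, pseudo-equatorial position anti to the C3–C2 bond, so C8 is set (S) by substrate control from C3.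

**Step 7**
Reactants: 14 tetracyclic phenol
Product: 15 ring-A salicylaldehyde (CHO between the free OH and C9)
Conditions: MgCl2, Et3N, (CH2O)n, MeCN, reflux
Reagents that add atoms: paraformaldehyde (as formaldehyde), C=O
Why: Magnesium-phenoxide-directed ortho-hydroxymethylation followed by hydride transfer to a second formaldehyde (the MgCl2/Et3N/paraformaldehyde ortho-formylation of phenols) acts only on ring A, the one ring with a free phenol, and of its two ortho sites the one para to the ring-B oxygen is the more nucleophilic, as with 3-alkoxyphenols.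

**Step 8**
Reactants: 15 ring-A salicylaldehyde
Product: 16 O-Boc salicylaldehyde (tert-butyl carbonate of 15)
Conditions: Boc2O, i-Pr2NEt, DMAP (cat.), THF, rt
Reagents that add atoms: di-tert-butyl dicarbonate, CC(C)(C)OC(=O)OC(=O)OC(C)(C)C
Why: DMAP-catalysed O-acylation of the single phenol sets up the second Boc-shift/elimination.

**Step 9**
Reactants: 16 O-Boc salicylaldehyde; 9 3,5-dimethoxyphenylmagnesium chloride; 5 (1S,4S,5S)-sulfonium tetrafluoroborate
Product: 20 heptamethyl ether of the target (2S,3S,8S,2'R,3'R), via ylide 17 (not isolated), via ortho-quinone methide 18 (not isolated), via betaine 19 (not isolated)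
Conditions: 9 (1.05 equiv), THF, −78 °C; then 17 [5 (1.5 equiv), LiN(SiMe3)2 (1.4 equiv), THF/CH2Cl2, −78 °C], −78 → 0 °C
Reagents that add atoms: none
Why: Proposed new method: the same sequence as in step 5 (aryl addition, Boc shift, loss of tert-butyl carbonate to ortho-quinone methide 18, conjugate addition of ylide 17, 5-exo-tet closure of O1' on C2' with return of sulfide 4) builds ring C; the closest known types are again the Grignard-triggered ortho-quinone methide release and the ortho-quinone methide/sulfonium ylide [4+1] annulation, and the enantiomeric sulfide sets C2' (R) by reagent control, with C3' (R) following from the trans closure, the resident centres lying on the far flank of ring A.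

**Step 10**
Reactants: 20 heptamethyl ether of the target
Product: 21 target (2S,3S,8S,2'R,3'R)
Conditions: BBr3 (excess), CH2Cl2, −78 °C → rt; then MeOH, H2O
Reagents that add atoms: none
Why: Lewis-acid cleavage of the seven aryl methyl ethers (bromide attacks the methyl of the O–B complex) frees the nine phenols; no alkene remains for cationic rearrangement, and any reversible ionisation of the benzylic C2–O bonds recloses to the favoured trans rings.

**Compound list**

1 | (1R,4R,5R)-isothiocineole [(1R,4R,5R)-4,7,7-trimethyl-6-thiabicyclo[3.2.1]octane] | C[C@@H]1CC[C@@H]2C[C@H]1SC2(C)C | starting material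
2 | 4-methoxybenzyl alcohol | COc1ccc(CO)cc1 | starting material
3 | (1R,4R,5R)-6-(4-methoxybenzyl)-4,7,7-trimethyl-6-thiabicyclo[3.2.1]octan-6-ium tetrafluoroborate, benzyl exo on sulfur | C[C@@H]1CC[C@@H]2C[C@H]1[S@@+](Cc1ccc(OC)cc1)C2(C)C.F[B-](F)(F)F | intermediate
4 | (1S,4S,5S)-isothiocineole | C[C@H]1CC[C@H]2C[C@@H]1SC2(C)C | starting material
5 | (1S,4S,5S)-6-(4-methoxybenzyl)-4,7,7-trimethyl-6-thiabicyclo[3.2.1]octan-6-ium tetrafluoroborate, enantiomer of 3 | C[C@H]1CC[C@H]2C[C@@H]1[S@+](Cc1ccc(OC)cc1)C2(C)C.F[B-](F)(F)F | intermediate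
6 | (E)-5-[2-(4-methoxyphenyl)ethenyl]benzene-1,3-diol (4'-O-methylresveratrol) | COc1ccc(/C=C/c2cc(O)cc(O)c2)cc1 | starting material
7 | 2,4-dihydroxy-6-[(E)-2-(4-methoxyphenyl)ethenyl]benzaldehyde | COc1ccc(/C=C/c2cc(O)cc(O)c2C=O)cc1 | intermediate
8 | di-tert-butyl {4-formyl-5-[(E)-2-(4-methoxyphenyl)ethenyl]-1,3-phenylene} bis(carbonate) | COc1ccc(/C=C/c2cc(OC(=O)OC(C)(C)C)cc(OC(=O)OC(C)(C)C)c2C=O)cc1 | intermediate
9 | 3,5-dimethoxyphenylmagnesium chloride | COc1cc(OC)cc([Mg]Cl)c1 | starting material
10 | sulfonium 4-methoxybenzylide from 3 (not isolated) | C[C@@H]1CC[C@@H]2C[C@H]1[S@@+]([CH-]c1ccc(OC)cc1)C2(C)C | intermediate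
11 | ortho-quinone methide of ring A carrying the 3,5-dimethoxyphenyl group on the exocyclic carbon, exocyclic C=C geometry not defined (not isolated) | O=C1C=C(OC(=O)OC(C)(C)C)C=C(/C=C/c2ccc(OC)cc2)C1=Cc1cc(OC)cc(OC)c1 | intermediate
12 | sulfonium phenoxide betaine from 10 and 11, drawn as the zwitterion (not isolated) | C[C@@H]1CC[C@@H]2C[C@H]1[S@@+]([C@@H](c1ccc(OC)cc1)[C@@H](c1cc(OC)cc(OC)c1)c1c([O-])cc(OC(=O)OC(C)(C)C)cc1/C=C/c1ccc(OC)cc1)C2(C)C | intermediate
13 | tert-butyl (2S,3S)-3-(3,5-dimethoxyphenyl)-2-(4-methoxyphenyl)-4-[(E)-2-(4-methoxyphenyl)ethenyl]-2,3-dihydro-1-benzofuran-6-yl carbonate | O1[C@H](c2ccc(OC)cc2)[C@@H](c2cc(OC)cc(OC)c2)c2c(/C=C/c3ccc(OC)cc3)cc(OC(=O)OC(C)(C)C)cc12 | intermediate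
14 | tetracyclic phenol, rings A, B and D: (2S,3S) ring B, (8S) ring D, four OMe, free OH on ring A | COc1ccc([C@@H]2Cc3c4c(cc(O)c3)O[C@H](c3ccc(OC)cc3)[C@H]4c3cc(OC)cc(OC)c32)cc1 | intermediate
15 | salicylaldehyde of 14 (CHO on ring A between OH and C9) | COc1ccc([C@@H]2Cc3c4c(cc(O)c3C=O)O[C@H](c3ccc(OC)cc3)[C@H]4c3cc(OC)cc(OC)c32)cc1 | intermediate
16 | tert-butyl carbonate of 15 | COc1ccc([C@@H]2Cc3c4c(cc(OC(=O)OC(C)(C)C)c3C=O)O[C@H](c3ccc(OC)cc3)[C@H]4c3cc(OC)cc(OC)c32)cc1 | intermediate
17 | sulfonium 4-methoxybenzylide from 5 (not isolated) | C[C@H]1CC[C@H]2C[C@@H]1[S@+]([CH-]c1ccc(OC)cc1)C2(C)C | intermediate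
18 | second ortho-quinone methide of ring A, exocyclic C=C geometry not defined (not isolated) | COc1ccc([C@@H]2CC3=C4C(=CC(=O)C3=Cc3cc(OC)cc(OC)c3)O[C@H](c3ccc(OC)cc3)[C@H]4c3cc(OC)cc(OC)c32)cc1 | intermediate
19 | sulfonium phenoxide betaine from 17 and 18, drawn as the zwitterion (not isolated) | COc1ccc([C@@H]2Cc3c4c(cc([O-])c3[C@@H](c3cc(OC)cc(OC)c3)[C@@H](c3ccc(OC)cc3)[S@+]5[C@H]6C[C@H](CC[C@@H]6C)C5(C)C)O[C@H](c3ccc(OC)cc3)[C@H]4c3cc(OC)cc(OC)c32)cc1 | intermediate
20 | heptamethyl ether of the target (2S,3S,8S,2'R,3'R) | COc1ccc([C@@H]2Cc3c4c(cc5c3[C@@H](c3cc(OC)cc(OC)c3)[C@H](c3ccc(OC)cc3)O5)O[C@H](c3ccc(OC)cc3)[C@H]4c3cc(OC)cc(OC)c32)cc1 | intermediate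
21 | CNP0136963.1 (2S,3S,8S,2'R,3'R) | Oc1ccc([C@@H]2Cc3c4c(cc5c3[C@@H](c3cc(O)cc(O)c3)[C@H](c3ccc(O)cc3)O5)O[C@H](c3ccc(O)cc3)[C@H]4c3cc(O)cc(O)c32)cc1 | target

**Step count and risks**

Total steps: 10. Longest linear sequence: 8 steps (6 → 21, steps 3 to 10).

Steps most likely to fail:

1. Step 5. The ylide may decay before the ortho-quinone methide is released (the two temperature windows may not overlap), the ylide or residual base may attack the aryl carbonate, or facial and trans control may erode. The fallback separates the events and uses known reaction types only: sulfinate addition to an ortho-quinone methide, then carbonate-induced sulfinate elimination from a 2-(1-sulfonylalkyl)phenol with [4+1] capture by a sulfonium ylide. It sets out from 8: Grignard reagent 9 in THF at −78 °C, then sodium 4-methylbenzenesulfinate in DMF on warming, traps 11 as the isolable 2-[(3,5-dimethoxyphenyl)(tosyl)methyl]phenol F1. F1 with salt 3 and Cs2CO3 in MeCN/CH2Cl2 at rt regenerates 11 and 10 slowly and side by side, and the annulation rejoins the route at 13.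

2. Step 9. The same timing problem may arise on a more hindered aldehyde, and the facial bias of the puckered ring D next to the reacting carbon may oppose the reagent. The fallback uses the same known two-step sequence and sets out from 16: Grignard reagent 9 at −78 °C, then sodium 4-methylbenzenesulfinate, gives the ring-A aryl(tosyl)methyl phenol F2. F2 with salt 5 and Cs2CO3 in MeCN/CH2Cl2 at rt rejoins the route at 20.

3. Step 6. The cationic manifold may branch: ionisation of the C2–O bond of ring B with capture by the alkene, tert-butylation of the electron-rich rings, or intermolecular alkylation. The fallback replaces protonation by halonium-induced Friedel–Crafts closure under non-acidic conditions and sets out from 13. N-bromosuccinimide in CH2Cl2 at −78 °C gives the ring-D bromide F3 (epimers at the CHBr carbon, of no consequence). (Me3Si)3SiH with AIBN in toluene at 80 °C removes the bromine to give the ring-D carbonate F4. K2CO3 in MeOH cleaves the carbonate and the route is rejoined at 14.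

**Further compounds**

F1 | step 5 | tert-butyl 3-[(3,5-dimethoxyphenyl)(4-methylbenzenesulfonyl)methyl]-4-hydroxy... ring-A sulfone: 2-[(3,5-dimethoxyphenyl)(tosyl)methyl]phenol carrying the para tert-butyl carbonate and the (E)-4-methoxystyryl group, racemic at the sulfonyl carbon | Cc1ccc(cc1)S(=O)(=O)C(c1cc(OC)cc(OC)c1)c1c(O)cc(OC(=O)OC(C)(C)C)cc1/C=C/c1ccc(OC)cc1
F2 | step 9 | ring-A aryl(tosyl)methyl phenol of the tetracycle (sulfonyl carbon between the free OH and C9, both epimers) | COc1ccc([C@@H]2Cc3c4c(cc(O)c3C(c3cc(OC)cc(OC)c3)S(=O)(=O)c3ccc(C)cc3)O[C@H](c3ccc(OC)cc3)[C@H]4c3cc(OC)cc(OC)c32)cc1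
F3 | step 6 | ring-D bromide: tert-butyl carbonate of 14 with Br on C9 (both epimers at C9) | COc1ccc([C@@H]2C(Br)c3c4c(cc(OC(=O)OC(C)(C)C)c3)O[C@H](c3ccc(OC)cc3)[C@H]4c3cc(OC)cc(OC)c32)cc1
F4 | step 6 | tert-butyl carbonate of 14 | COc1ccc([C@@H]2Cc3c4c(cc(OC(=O)OC(C)(C)C)c3)O[C@H](c3ccc(OC)cc3)[C@H]4c3cc(OC)cc(OC)c32)cc1
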